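(Readings and results are calculated from invented constants.)

The slowness in these runs sits in two places. Wednesday's electrophile still reads 14.5% at 10.0 min and 3.6% at 40.0 min, and the isomer of the product trails the electrophile that has reacted.

| flask | electrophile | nucleophile | free base | protic impurity | remark | time |
|---|---|---|---|---|---|---|
| Monday's | 0.024 M | 0.0494 M (fed, over 4.0 min) | 0.141 M | 4.7 mM | run made earlier |  |
| Wednesday's | 0.035 M | 0.0494 M (fed, over 4.0 min) | 0.141 M | 4.7 mM | run made earlier |  |
| flask | 0.047 M | 0.0494 M (fed, over 4.0 min) | 0.141 M | 4.70 mM |  | 30 min |

| run | time / min | electrophile / % | isomer of the product / % |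
|---|---|---|---|
| Monday's | 2.00 | 53.6 | 3.4 |
| Monday's | 6.00 | 4.0 | 21.0 |
| Monday's | 10.0 | 1.9 | 30.8 |
| Monday's | 15.0 | 0 | 36.2 |
| Monday's | 20.0 | 0 | 36.8 |
| Monday's | 30.0 | 0 | 37.0 |
| Monday's | 40.0 | 0.4 | 37.5 |
| Wednesday's | 5.00 | 27.5 | 11.5 |
| Wednesday's | 10.0 | 14.5 | 24.6 |
| Wednesday's | 15.0 | 12.5 | 29.8 |
| Wednesday's | 20.0 | 8.9 | 32.2 |
| Wednesday's | 25.0 | 7.7 | 33.5 |
| Wednesday's | 30.0 | 6.2 | 35.7 |
| Wednesday's | 40.0 | 3.6 | 36.0 |

(readings scatter by 1 percentage point)



1. how much electrophile the flask holds at 30 min, in percent of the electrophile charged
2. how much isomer of the product the flask holds at 30 min, in percent of the electrophile charged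

- Follow one electrophile molecule through the flask. At the first fork, it has reacted by the asked time or it has not. At the second fork, a reacted molecule sits as product or as isomer.
- Take the last readings. Monday gives 0.377 and Wednesday gives 0.373, though Wednesday charged more electrophile than Monday.
- Their mean, 0.375, is the isomer share, the part of the reacted electrophile found as isomer.
- But you should doubt this, because the share is a late value. At 6.00 min, Monday read 0.219.
- So measure the lag. Between 6.00 min and 10.0 min, Monday's gap to the share shrinks with a half-life reading 3.08 min. That is shorter than the asked 30 min, so the flask can carry the share.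
- Another doubt remains: the flask will still be reacting then, and fresh material lags. At Wednesday's late rate, that costs about 0.5 percentage points of isomer, less than the scatter. The flask may fall faster, but you can keep the rule: isomer equals share times electrophile reacted.
- The forecast says 15% electrophile and 31% isomer, on the ground that “isomer plateaus at about 37% of converted electrophile”. On its electrophile, my share gives 31.9%, slightly above its isomer, and the lag covers part of that difference.
- The flask gives 18.7% electrophile and 29.9% isomer, inside the forecast's margins.

    electrophile + nucleophile → acid set free + target (k = 3.10 M⁻¹ s⁻¹)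
    nucleophile + acid set free ⇌ protonated nucleophile, settled at all times (K = 1.80 × 10⁵ M⁻¹)
    acid set free + free base ⇌ salt of the base (K = 490 M⁻¹, k = 11.0 M⁻¹ s⁻¹)
    target ⇌ isomer of the product (K = 0.600, k = 0.00150 s⁻¹)
    nucleophile + protic impurity → quenched reagent (k = 2.20 M⁻¹ s⁻¹)

- So the flask stands at an isomer share of 0.368 at 30.0 min. Target holds 51.4% of the electrophile charged, and unbound nucleophile, the limiting reagent here, is down to 0.161% of its charge. Now take a neighbour flask charged with 0.080 M electrophile, otherwise like this flask. Its 44.5% of electrophile left means 55.5% reacted, and the share turns that into 20.8% isomer. The neighbour flask holds 20.4% isomer.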